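Readings and results were computed for substances that don't exist; scatter was added.

We decide to follow one ratio through these flasks, [G]/[X], and to ask at each moment what it stands against.

| flask | G | J | remark | time |
|---|---|---|---|---|
| amber | 0.54 M | 0.50 M | run made earlier |  |
| teal | 1.6 M | 0.50 M | run made earlier |  |
| Monday's | 0.80 M | 0.500 M |  | 12 h |
| Saturday's | 0.80 M | 1.00 M |  | 12 h |
| Tuesday's | 0.80 M | 2.00 M |  | 12 h |

| run | time / h | X / % | G / % |
|---|---|---|---|
| amber | 0.667 | 8.3 | 92.5 |
| amber | 2.00 | 17.9 | 80.1 |
| amber | 3.00 | 23.8 | 71.9 |
| amber | 5.00 | 30.5 | 64.0 |
| amber | 8.00 | 36.8 | 53.0 |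
| teal | 1.33 | 11.9 | 87.5 |
| teal | 3.00 | 17.6 | 79.4 |
| teal | 4.00 | 20.9 | 77.8 |
| teal | 6.00 | 21.7 | 75.5 |
| teal | 8.00 | 22.7 | 72.3 |

(scatter of a reading: 0.5 percentage points)

- no earlier run changes the charge of J; that part of a forecast is a guess
- "hardly changes" means that all values lie within two and a half points (for a concentration: within two and a half percent of the largest)

- amount of X at the end, in percent of the G charged for Monday's, Saturday's, Tuesday's, in this order
- the shape of the row from first to last (hardly changes / rises, then falls / falls all the way / rises all the way / falls, then rises)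

In the first instants [X] is near zero, so X is being made and barely used. The amber run shows that this doesn't last: G and X together fall from 95.7 % to 89.8 % of the G charged between 3.00 h and 8.00 h, so we take it that X goes on to exchange a second J. Each step takes one J, so in our reckoning [J] stands on both sides of the comparison and cancels. Dividing the loss from that sum by the loss of G, and multiplying by the mean [G]/[X], gives 0.643, a reading that carries the scatter of a small difference. We call it the turning ratio, the [G]/[X] at which X is used as fast as it is made; the usual term is selectivity factor.

In the middle of a run [G]/[X] falls, and in this reckoning [J] changes how quickly, not where X turns. We call the first step's rate constant times the time integral of [J] the exchange dose; integrating the two steps with this ratio puts the turn at a dose of 1.24, with X at 45.1 % of the G charged, after 0.968 J spent per G. Monday's charge holds 0.625 J per G, which is less, so there J is the limiting reagent and X should end on the rising side. Saturday's holds 1.25, which is more, and Tuesday's 2.50. Amber's early loss of G, scaled by [J] and time with J held at its charge, gives exchange doses of 2.66 for Saturday's and 5.33 for Tuesday's, both more than the 1.24 at the turn. J falls as it is used, so we place Saturday's near the turn and Tuesday's past it.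

The forecast, which says of Saturday's “conversion sits near the X maximum”, gives 34 %, 40 % and 22 %: rises, then falls.

The flasks give 34.2 %, 42.5 % and 25.0 %: rises, then falls.

    G + J → E + X (k = 6.90 × 10⁻⁵ M⁻¹ s⁻¹)
    X + J → E + Z (k = 3.90 × 10⁻⁵ M⁻¹ s⁻¹)
    X ⇌ L (K = 1.90, k = 4.10 × 10⁻⁶ s⁻¹)

At 12.0 h Monday's flask still makes X 1.16 times as fast as it uses it, each step taken net. Saturday's ends with [G]/[X] at 0.605, close to the turning ratio, and its X stands at 43.0 % at 6.00 h and 42.5 % at 12.0 h. Tuesday's ratio is already 0.332 at 6.00 h, below 0.643, and its X goes from 40.9 % there to 25.0 % at 12.0 h.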